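**Plan**

- Numbering (2-oxabicyclo[8.4.0]tetradecane core): C1 = methyl-bearing ether carbon of the cyclohexane, O2, C3 = methyl/vinyl carbon, C6–C7 = epoxide, C10 = ring-fusion CH, C11 = CMe2, C12 = CHBr, C13 and C14 = ring CH2 groups.
- Cuts, in order: C12–Br (back to an alkenyl bromide and a C12 ketone); the epoxide (back to the (E)-C6=C7 alkene); C8–C9 (ten-membered ring, sulfone alkylation); then C13–C14 and C1–C10 together (cyclohexane); last the C1=C14 enol ether, back to the acetate of (R)-linalool.
- Enabling feature: in the cyclohexane, C1 with its methyl group, O2 and the ring CH2 C14 is a hidden isopropenyl ether (electron-rich two-carbon unit). C13–C12(=O)–C11–C10 is a hidden α-keto radical carrying a vinyl sulfone (four-carbon unit, electrophilic radical at C13, radical acceptor at C10).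
- Forward: two fragments are joined by a radical [4+2] annulation that builds the cyclohexanone (C13–C14, then C1–C10). The ten-membered oxacycle is then closed at C8–C9 and the sulfone removed. The ketone goes through its enol triflate to the alkenyl bromide, C6=C7 is epoxidised, and hydrogen atom transfer hydrogenation sets C12.
- Stereochemistry: C3 comes from (R)-linalool. C1 and C10 arise as a trans pair from the chair transition state of the 6-exo closure; C3 is too remote to bias their sense, so the wanted diastereomer is separated. C6 and C7 are set by reagent control (Shi epoxidation). C12 is set by axial hydrogen delivery to a C12 radical.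

Key step: step 8

Remark: (R)-linalool of high enantiomeric purity, 4-hydroxy-3,3-dimethylbutan-2-one and diethyl [(phenylsulfonyl)methyl]phosphonate are taken as commercial.

**Route**

Step 1
Reactants: 1 (R)-linalool, (3R)-3,7-dimethylocta-1,6-dien-3-ol
Product: 2 (R)-linalyl acetate, (3R)-3,7-dimethylocta-1,6-dien-3-yl acetate
Conditions: Ac2O, Et3N, DMAP (cat.), CH2Cl2, 25 °C
Reagents that add atoms: acetic anhydride, CC(=O)OC(C)=O
Why: Nucleophilic catalysis by DMAP (Steglich-type acylation) esterifies the hindered tertiary allylic alcohol without touching the C3 stereocentre or the alkenes.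

Step 2
Reactants: 2 (R)-linalyl acetate
Product: 3 (3R,6E)-8-hydroxy-3,7-dimethylocta-1,6-dien-3-yl acetate
Conditions: SeO2 (cat.), t-BuOOH, salicylic acid (cat.), CH2Cl2, 25 °C
Reagents that add atoms: tert-butyl hydroperoxide, CC(C)(C)OO
Why: Riley-type SeO2 allylic oxidation (ene reaction, then [2,3]-sigmatropic shift) with t-BuOOH as terminal oxidant hydroxylates the (E)-methyl group of the electron-rich trisubstituted alkene and leaves the vinyl group and the acetate alone.

Step 3
Reactants: 3 (3R,6E)-8-hydroxy-3,7-dimethylocta-1,6-dien-3-yl acetate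
Product: 5 (3R,6E)-8-chloro-3,7-dimethylocta-1,6-dien-3-yl acetate, via allylic mesylate 4 (not isolated)
Conditions: MsCl, Et3N, CH2Cl2, −40 °C; then LiCl, THF, 0 °C
Reagents that add atoms: lithium chloride, [Li+].[Cl-]
Why: Mesylation followed by SN2 displacement with chloride at the primary allylic carbon (no allylic transposition, E geometry kept) installs the leaving group for the later ring closure, an allylic chloride being chosen because it tolerates Cp2Ti=CH2 in step 4 and reacts only slowly with silyl radicals in step 8.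

Step 4
Reactants: 5 (3R,6E)-8-chloro-3,7-dimethylocta-1,6-dien-3-yl acetate
Product: 6 (3R,6E)-8-chloro-3,7-dimethyl-3-(prop-1-en-2-yloxy)octa-1,6-diene
Conditions: Tebbe reagent Cp2Ti(μ-Cl)(μ-CH2)AlMe2, pyridine (cat.), THF–toluene, −40 to 0 °C
Reagents that add atoms: Tebbe reagent Cp2Ti(μ-Cl)(μ-CH2)AlMe2, C[Al-]1(C)C[Ti](C2C=CC=C2)(C2C=CC=C2)[Cl+]1
Why: Tebbe methylenation of the ester carbonyl ([2+2] addition of the methylidene Cp2Ti=CH2, then cycloreversion) turns the tertiary acetate into the isopropenyl ether C14=C1 with the O2–C3 bond already in place, and the product, an allyl vinyl ether, is kept at or below 25 °C from here on so that no Claisen rearrangement sets in.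

Step 5
Reactants: 7 4-hydroxy-3,3-dimethylbutan-2-one
Product: 8 2,2-dimethyl-3-oxobutanal
Conditions: TEMPO (cat.), PhI(OAc)2, CH2Cl2, 25 °C
Reagents that add atoms: none
Why: TEMPO-catalysed oxidation (oxoammonium ion, PhI(OAc)2 as terminal oxidant) of the neopentyl primary alcohol gives the non-enolisable aldehyde without over-oxidation.

Step 6
Reactants: 8 2,2-dimethyl-3-oxobutanal; 9 diethyl [(phenylsulfonyl)methyl]phosphonate
Product: 10 (4E)-3,3-dimethyl-5-(phenylsulfonyl)pent-4-en-2-one
Conditions: NaH, THF, 0 to 25 °C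
Reagents that add atoms: none
Why: Horner–Wadsworth–Emmons olefination of the aldehyde, which is more electrophilic than the hindered methyl ketone, by the sulfonyl-stabilised phosphonate anion gives the (E)-vinyl sulfone C9=C10.

Step 7
Reactants: 10 (4E)-3,3-dimethyl-5-(phenylsulfonyl)pent-4-en-2-one
Product: 11 (4E)-1-bromo-3,3-dimethyl-5-(phenylsulfonyl)pent-4-en-2-one
Conditions: Br2, AcOH, 25 °C
Reagents that add atoms: bromine, BrBr
Why: Acid-catalysed α-bromination through the enol, which can form only toward the methyl group because C11 is quaternary, gives the bromomethyl ketone while the electron-poor vinyl sulfone does not add bromine.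

Step 8
Reactants: 11 (4E)-1-bromo-3,3-dimethyl-5-(phenylsulfonyl)pent-4-en-2-one; 6 (3R,6E)-8-chloro-3,7-dimethyl-3-(prop-1-en-2-yloxy)octa-1,6-diene
Product: 12 (3S,4S)-4-{[(3R,6E)-8-chloro-3,7-dimethylocta-1,6-dien-3-yl]oxy}-2,2,4-trimethyl-3-[(phenylsulfonyl)methyl]cyclohexan-1-one
Conditions: (Me3Si)3SiH (slow addition), Et3B (cat.), air, benzene, 20 °C
Reagents that add atoms: none
Why: The silyl radical abstracts bromine from 11 and the electrophilic α-keto radical at C13 adds to the CH2 terminus (C14) of the isopropenyl ether of 6, the most nucleophilic alkene present, which forms C13–C14 and leaves a nucleophilic tertiary α-alkoxy radical at C1; this radical closes onto C10, the β-carbon of the vinyl sulfone, which forms C1–C10, and the α-sulfonyl radical at C9 takes hydrogen from the silane. The closest known reaction type is the polarity-alternating radical addition–cyclisation (radical [4+2] annulation) of α-halo carbonyl compounds that carry a tethered Michael acceptor with electron-rich alkenes. The cyclohexanone ring closes in the 6-exo-trig mode, helped by the gem-dimethyl group at C11 (Thorpe–Ingold effect). In the chair-like transition state the sulfonylvinyl arm at C10 and the much larger tertiary alkoxy group at C1 are expected to lie pseudo-equatorial and the C1 methyl group axial, which sets the trans relation of O2 and C9; the remote C3 centre is not expected to bias the sense of this pair, so 12 is separated by chromatography from the diastereomer in which C1 and C10 are both inverted. The step needs chemoselective attack on the enol ether instead of the C6=C7 and vinyl alkenes (polarity matching of the electrophilic radical), ring closure faster than hydrogen transfer (slow silane addition and an activated acceptor, which also outruns 6-exo attack of the C1 radical on C6=C7), and a temperature of 20 °C so that the allyl vinyl ether does not undergo Claisen rearrangement.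

Step 9
Reactants: 12 (3S,4S)-4-{[(3R,6E)-8-chloro-3,7-dimethylocta-1,6-dien-3-yl]oxy}-2,2,4-trimethyl-3-[(phenylsulfonyl)methyl]cyclohexan-1-one
Product: 13 (1S,3R,6E,10S)-3-ethenyl-1,3,7,11,11-pentamethyl-9-(phenylsulfonyl)-2-oxabicyclo[8.4.0]tetradec-6-en-12-one (C9 epimers)
Conditions: KN(SiMe3)2 (2.2 equiv), THF, −78 to −20 °C, 0.002 M
Reagents that add atoms: none
Why: Intramolecular SN2 alkylation of a sulfone-stabilised carbanion by the primary allylic chloride, the classical closure of (E)-cyclodecenes, forms C8–C9 and the ten-membered oxacycle, the ketone being held as its enolate while the more basic and more nucleophilic α-sulfonyl carbanion of the dianion reacts under high dilution, and the new C9 centre is removed in step 10.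

Step 10
Reactants: 13 (1S,3R,6E,10S)-3-ethenyl-1,3,7,11,11-pentamethyl-9-(phenylsulfonyl)-2-oxabicyclo[8.4.0]tetradec-6-en-12-one
Product: 14 (1S,3R,6E,10S)-3-ethenyl-1,3,7,11,11-pentamethyl-2-oxabicyclo[8.4.0]tetradec-6-en-12-one
Conditions: Na(Hg), Na2HPO4, MeOH–THF, −20 °C
Reagents that add atoms: none
Why: Julia-type reductive desulfonylation (electron transfer from Na(Hg), C–S cleavage, protonation) replaces the sulfone at C9 by hydrogen without reducing the hindered ketone or the alkenes.

Step 11
Reactants: 14 (1S,3R,6E,10S)-3-ethenyl-1,3,7,11,11-pentamethyl-2-oxabicyclo[8.4.0]tetradec-6-en-12-one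
Product: 15 (1S,3R,6E,10S)-3-ethenyl-1,3,7,11,11-pentamethyl-2-oxabicyclo[8.4.0]tetradeca-6,12-dien-12-yl trifluoromethanesulfonate
Conditions: KN(SiMe3)2, PhNTf2, THF, −78 °C
Reagents that add atoms: N-phenylbis(trifluoromethanesulfonimide), O=S(=O)(N(c1ccccc1)S(=O)(=O)C(F)(F)F)C(F)(F)F
Why: Deprotonation can occur only at C13 because C11 is quaternary, and O-sulfonylation of the potassium enolate by PhNTf2 gives a single enol triflate.

Step 12
Reactants: 15 (1S,3R,6E,10S)-3-ethenyl-1,3,7,11,11-pentamethyl-2-oxabicyclo[8.4.0]tetradeca-6,12-dien-12-yl trifluoromethanesulfonate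
Product: 16 (1S,3R,6E,10S)-12-bromo-3-ethenyl-1,3,7,11,11-pentamethyl-2-oxabicyclo[8.4.0]tetradeca-6,12-diene
Conditions: Ni(cod)2 (cat.), LiBr, DMA–THF, 25 °C
Reagents that add atoms: lithium bromide, [Li+].[Br-]
Why: Nickel-catalysed halide exchange of an enol triflate (oxidative addition of the C–O bond to zerovalent nickel, triflate/bromide exchange, C–Br reductive elimination) places bromine on C12 with no stereocentre involved.

Step 13
Reactants: 16 (1S,3R,6E,10S)-12-bromo-3-ethenyl-1,3,7,11,11-pentamethyl-2-oxabicyclo[8.4.0]tetradeca-6,12-diene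
Product: 17 (1S,3R,6S,7S,10S)-12-bromo-3-ethenyl-6,7-epoxy-1,3,7,11,11-pentamethyl-2-oxabicyclo[8.4.0]tetradec-12-ene
Conditions: ent-Shi ketone (cat., enantiomer of the D-fructose-derived ketone), KHSO5 (Oxone), K2CO3, Bu4NHSO4, MeCN–CH2(OMe)2–aqueous buffer pH 10.5, 0 °C
Reagents that add atoms: potassium peroxymonosulfate, [K+].[O-]S(=O)(=O)OO
Why: Shi epoxidation (chiral dioxirane, spiro transition state) attacks only the electron-rich trisubstituted (E)-C6=C7 bond, the bromoalkene and the vinyl group being electron-poor or monosubstituted, and the catalyst enantiomer opposite to the D-fructose-derived one, which gives (R,R)-epoxides from such alkenes, sets C6 and C7 as (S,S) under reagent control.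

Step 14
Reactants: 17 (1S,3R,6S,7S,10S)-12-bromo-3-ethenyl-6,7-epoxy-1,3,7,11,11-pentamethyl-2-oxabicyclo[8.4.0]tetradec-12-ene
Product: 18 (1S,3R,6S,7S,10S,12S)-12-bromo-3-ethenyl-6,7-epoxy-1,3,7,11,11-pentamethyl-2-oxabicyclo[8.4.0]tetradecane (CNP0243863.1)
Conditions: Mn(dpm)3 (cat.), PhSiH3, t-BuOOH, i-PrOH, 22 °C
Reagents that add atoms: none
Why: Mukaiyama-type metal-hydride hydrogen atom transfer hydrogenation delivers hydrogen to C13 to give the α-bromo radical at C12, which should take the second hydrogen on its axial face, anti to the axial C11 methyl group (the face that small hydrides use on 2,2-dimethylcyclohexanones), so that bromine ends equatorial (12S), while the C–Br bond and the epoxide survive these radical conditions and the hindered monosubstituted C3 vinyl group should react more slowly than the trisubstituted bromoalkene.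

**Compound list**

1 | (R)-linalool, (3R)-3,7-dimethylocta-1,6-dien-3-ol | C=C[C@](C)(O)CCC=C(C)C | starting material
2 | (R)-linalyl acetate, (3R)-3,7-dimethylocta-1,6-dien-3-yl acetate | C=C[C@](C)(OC(C)=O)CCC=C(C)C | intermediate
3 | (3R,6E)-8-hydroxy-3,7-dimethylocta-1,6-dien-3-yl acetate | C=C[C@](C)(OC(C)=O)CC/C=C(\C)CO | intermediate
4 | allylic mesylate, (2E,6R)-6-acetoxy-2,6-dimethylocta-2,7-dien-1-yl methanesulfonate | C=C[C@](C)(OC(C)=O)CC/C=C(\C)COS(C)(=O)=O | intermediate
5 | (3R,6E)-8-chloro-3,7-dimethylocta-1,6-dien-3-yl acetate | C=C[C@](C)(OC(C)=O)CC/C=C(\C)CCl | intermediate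
6 | (3R,6E)-8-chloro-3,7-dimethyl-3-(prop-1-en-2-yloxy)octa-1,6-diene | C=C[C@](C)(OC(C)=C)CC/C=C(\C)CCl | intermediate
7 | 4-hydroxy-3,3-dimethylbutan-2-one | CC(=O)C(C)(C)CO | starting material
8 | 2,2-dimethyl-3-oxobutanal | CC(=O)C(C)(C)C=O | intermediate
9 | diethyl [(phenylsulfonyl)methyl]phosphonate | CCOP(=O)(CS(=O)(=O)c1ccccc1)OCC | starting material
10 | (4E)-3,3-dimethyl-5-(phenylsulfonyl)pent-4-en-2-one | CC(=O)C(C)(C)/C=C/S(=O)(=O)c1ccccc1 | intermediate
11 | (4E)-1-bromo-3,3-dimethyl-5-(phenylsulfonyl)pent-4-en-2-one | O=C(CBr)C(C)(C)/C=C/S(=O)(=O)c1ccccc1 | intermediate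
12 | (3S,4S)-4-{[(3R,6E)-8-chloro-3,7-dimethylocta-1,6-dien-3-yl]oxy}-2,2,4-trimethyl-3-[(phenylsulfonyl)methyl]cyclohexan-1-one | C=C[C@](C)(O[C@@]1(C)CCC(=O)C(C)(C)[C@@H]1CS(=O)(=O)c1ccccc1)CC/C=C(\C)CCl | intermediate
13 | (1S,3R,6E,10S)-3-ethenyl-1,3,7,11,11-pentamethyl-9-(phenylsulfonyl)-2-oxabicyclo[8.4.0]tetradec-6-en-12-one, C9 epimers | C=C[C@@]1(C)CC/C=C(C)/CC(S(=O)(=O)c2ccccc2)[C@H]2C(C)(C)C(=O)CC[C@]2(C)O1 | intermediate
14 | (1S,3R,6E,10S)-3-ethenyl-1,3,7,11,11-pentamethyl-2-oxabicyclo[8.4.0]tetradec-6-en-12-one | C=C[C@@]1(C)CC/C=C(C)/CC[C@H]2C(C)(C)C(=O)CC[C@]2(C)O1 | intermediate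
15 | (1S,3R,6E,10S)-3-ethenyl-1,3,7,11,11-pentamethyl-2-oxabicyclo[8.4.0]tetradeca-6,12-dien-12-yl trifluoromethanesulfonate | C=C[C@@]1(C)CC/C=C(C)/CC[C@H]2C(C)(C)C(OS(=O)(=O)C(F)(F)F)=CC[C@]2(C)O1 | intermediate
16 | (1S,3R,6E,10S)-12-bromo-3-ethenyl-1,3,7,11,11-pentamethyl-2-oxabicyclo[8.4.0]tetradeca-6,12-diene | C=C[C@@]1(C)CC/C=C(C)/CC[C@H]2C(C)(C)C(Br)=CC[C@]2(C)O1 | intermediate
17 | (1S,3R,6S,7S,10S)-12-bromo-3-ethenyl-6,7-epoxy-1,3,7,11,11-pentamethyl-2-oxabicyclo[8.4.0]tetradec-12-ene | C=C[C@@]1(C)CC[C@@H]2O[C@@]2(C)CC[C@H]2C(C)(C)C(Br)=CC[C@]2(C)O1 | intermediate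
18 | (1S,3R,6S,7S,10S,12S)-12-bromo-3-ethenyl-6,7-epoxy-1,3,7,11,11-pentamethyl-2-oxabicyclo[8.4.0]tetradecane | C=C[C@@]1(C)CC[C@@H]2O[C@@]2(C)CC[C@H]2C(C)(C)[C@@H](Br)CC[C@]2(C)O1 | target

**Step count**

Total: 14 steps. Longest linear sequence: 11 steps (steps 1–4 and 8–14, from 1 to 18).

**Steps most likely to fail**

Step 8. Hydrogen transfer from the silane may reach the α-keto radical or the α-alkoxy radical before the carbon–carbon bonds form, so that 10 or an open-chain adduct results. β-Scission of the tertiary allylic C–O bond of the α-alkoxy radical may compete, and the ring closure may show low facial selectivity. The fallback replaces the reductive chain by a degenerative xanthate group transfer, in which no hydrogen donor is present while the two bonds form; it leaves the facial outcome of the closure unchanged. It sets out from 11, whose bromide is displaced by KSC(S)OEt (acetone, 0 °C) to give O-ethyl S-[(4E)-3,3-dimethyl-2-oxo-5-(phenylsulfonyl)pent-4-en-1-yl] carbonodithioate F1. F1 and 6 with Et3B and air (1,2-dichloroethane, 20 °C) should undergo group-transfer addition and 6-exo cyclisation to the α-sulfonyl xanthate (3S,4S)-4-{[(3R,6E)-8-chloro-3,7-dimethylocta-1,6-dien-3-yl]oxy}-3-{[(ethoxycarbonothioyl)sulfanyl](phenylsulfonyl)methyl}-2,2,4-trimethylcyclohexan-1-one F2. (Me3Si)3SiH with Et3B then cleaves the C–S bond of the xanthate, and the route is rejoined at 12.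

Step 9. Alkylation through the ketone enolate at C13, or intermolecular alkylation, may compete with closure of the ten-membered ring. The fallback masks the ketone so that only one carbanion can form. It sets out from 12: KN(SiMe3)2 (1 equiv) and t-BuMe2SiCl (THF, −78 °C) give the C12 tert-butyldimethylsilyl enol ether of 12, F3. A second equivalent of KN(SiMe3)2 at high dilution closes the ring through the α-sulfonyl carbanion to (1S,3R,6E,10S)-12-[(tert-butyldimethylsilyl)oxy]-3-ethenyl-1,3,7,11,11-pentamethyl-9-(phenylsulfonyl)-2-oxabicyclo[8.4.0]tetradeca-6,12-diene F4. Bu4NF buffered with AcOH cleaves the silyl enol ether, and the route is rejoined at 13.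

Step 14. Hydrogen atom transfer may also reduce the C3 vinyl group, deliver hydrogen to the wrong face of the C12 radical, or cleave the C–Br bond. The fallback installs bromine by substitution instead of hydrogenation, though displacement at this neopentyl centre is itself hindered. It sets out from 14: Shi epoxidation under the conditions of step 13 gives the epoxy ketone (1S,3R,6S,7S,10S)-3-ethenyl-6,7-epoxy-1,3,7,11,11-pentamethyl-2-oxabicyclo[8.4.0]tetradecan-12-one F5. LiBH(s-Bu)3 (THF, −78 °C) attacks from the equatorial side to give the axial alcohol (1S,3R,6S,7S,10S,12R)-3-ethenyl-6,7-epoxy-1,3,7,11,11-pentamethyl-2-oxabicyclo[8.4.0]tetradecan-12-ol F6. Appel bromination (CBr4, PPh3, CH2Cl2, 0 °C) with inversion at C12 then comes back to the route at 18.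

**Further compounds**

F1 | step 8 | O-ethyl S-[(4E)-3,3-dimethyl-2-oxo-5-(phenylsulfonyl)pent-4-en-1-yl] carbonodithioate | CCOC(=S)SCC(=O)C(C)(C)/C=C/S(=O)(=O)c1ccccc1
F2 | step 8 | (3S,4S)-4-{[(3R,6E)-8-chloro-3,7-dimethylocta-1,6-dien-3-yl]oxy}-3-{[(ethoxycarbonothioyl)sulfanyl](phenylsulfonyl)methyl}-2,2,4-trimethylcyclohexan-1-one | C=C[C@](C)(O[C@@]1(C)CCC(=O)C(C)(C)[C@@H]1C(SC(=S)OCC)S(=O)(=O)c1ccccc1)CC/C=C(\C)CCl
F3 | step 9 | C12 tert-butyldimethylsilyl enol ether of 12 | C=C[C@](C)(O[C@@]1(C)CC=C(O[Si](C)(C)C(C)(C)C)C(C)(C)[C@@H]1CS(=O)(=O)c1ccccc1)CC/C=C(\C)CCl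
F4 | step 9 | (1S,3R,6E,10S)-12-[(tert-butyldimethylsilyl)oxy]-3-ethenyl-1,3,7,11,11-pentamethyl-9-(phenylsulfonyl)-2-oxabicyclo[8.4.0]tetradeca-6,12-diene | C=C[C@@]1(C)CC/C=C(C)/CC(S(=O)(=O)c2ccccc2)[C@H]2C(C)(C)C(O[Si](C)(C)C(C)(C)C)=CC[C@]2(C)O1
F5 | step 14 | (1S,3R,6S,7S,10S)-3-ethenyl-6,7-epoxy-1,3,7,11,11-pentamethyl-2-oxabicyclo[8.4.0]tetradecan-12-one | C=C[C@@]1(C)CC[C@@H]2O[C@@]2(C)CC[C@H]2C(C)(C)C(=O)CC[C@]2(C)O1
F6 | step 14 | (1S,3R,6S,7S,10S,12R)-3-ethenyl-6,7-epoxy-1,3,7,11,11-pentamethyl-2-oxabicyclo[8.4.0]tetradecan-12-ol | C=C[C@@]1(C)CC[C@@H]2O[C@@]2(C)CC[C@H]2C(C)(C)[C@H](O)CC[C@]2(C)O1
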